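**Retrosynthetic overview**

1. Numbering (germacranolide style): ring A is the ten-membered carbocycle C1–C10 (C1=C10 alkene, C14 on C10, methyl C15 on C4, glycolate on C8). Ring B is the γ-lactone O–C6–C7–C11–C12, and C13 is the exocyclic methylene carbon.
2. Enabling feature: O8 on C8 stands 1,3 to C11 across C7, so C13 can be tied to O8 as a temporary tetrahydrofuran (ring C: O8–C8–C7–C11–C13). This masks the acrylate and the C8 hydroxyl together and puts C11 within 5-exo reach of C7. The cis H6/H7 fusion of ring B equals a syn addition to a Z C6=C7 alkene.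
3. Key disconnection: the lactone O–C6 bond and the C11–C7 bond are cut together. This takes the cis-fused B/C bicycle 15 back to the acyclic Z-allylic (alkoxymethyl)malonate 13 (iodocarbocyclisation–lactonisation).
4. Ring order: C and B together (step 9), then A by ring-closing metathesis at C1=C10 (step 11). Ring C is then opened again (Me2BBr, DBU) to free C8–OH and C11=C13. Glycolate, C14 oxidation and acetate come last.
5. Compound 13 comes from (S)-citronellal (C1–C6, C15), a diazophosphonate carbon (C7), DMF (C8), a methallylstannane (C9, C10, C14) and di-tert-butyl methylenemalonate (C11–C13).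

Key step: step 9

Remark: the ring-cis C1=C10 alkene carries the descriptor Z while C14 is a methyl group and E once C14 bears oxygen; the geometry itself does not change.

**Step 1**
Reactants: 1 (S)-citronellal [(3S)-3,7-dimethyloct-6-enal]
Product: 2 (4S)-4,8-dimethylnon-7-en-1-yne
Conditions: dimethyl (1-diazo-2-oxopropyl)phosphonate, K2CO3, MeOH, 0 °C → rt
Reagents that add atoms: dimethyl (1-diazo-2-oxopropyl)phosphonate, COP(=O)(OC)C(=[N+]=[N-])C(C)=O
Why: Seyferth–Gilbert homologation in the Ohira–Bestmann variant turns the aldehyde carbon C6 into the terminal alkyne C6≡C7 under mild base, and the C4 stereocentre, β to the carbonyl group, is not touched.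

**Step 2**
Reactants: 2 (4S)-4,8-dimethylnon-7-en-1-yne
Product: 3 (4S)-4-methylhept-6-ynal
Conditions: O3, CH2Cl2, −78 °C, stopped at consumption of 2; Me2S, −78 °C → rt
Reagents that add atoms: ozone, [O-][O+]=O
Why: Criegee ozonolysis with reductive work-up is chemoselective because the electron-rich trisubstituted alkene reacts with ozone far faster than the terminal alkyne, and it lays C1 bare as an aldehyde.

**Step 3**
Reactants: 3 (4S)-4-methylhept-6-ynal
Product: 4 (5S)-5-methyloct-1-en-7-yne
Conditions: MePPh3Br, KOtBu, THF, 0 °C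
Reagents that add atoms: methyltriphenylphosphonium bromide, C[P+](c1ccccc1)(c1ccccc1)c1ccccc1.[Br-]
Why: Wittig methylenation converts C1 into the monosubstituted alkene needed for the later metathesis, and the ylide is not basic enough to consume the alkyne C–H.

**Step 4**
Reactants: 4 (5S)-5-methyloct-1-en-7-yne
Product: 6 (5S)-5-methylnon-8-en-2-ynal, via lithium acetylide 5 (not isolated)
Conditions: n-BuLi, THF, −78 °C; DMF, −78 → 0 °C; poured into aq KH2PO4
Reagents that add atoms: N,N-dimethylformamide, CN(C)C=O
Why: Formylation of the lithium acetylide with DMF adds C8 at the aldehyde level, and the buffered inverse quench keeps the liberated amine from adding to the ynal.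

**Step 5**
Reactants: 6 (5S)-5-methylnon-8-en-2-ynal
Product: 7 (4S,8S)-2,8-dimethyldodeca-1,11-dien-5-yn-4-ol
Conditions: tributyl(2-methylallyl)stannane, (S)-BINOL (20 mol %), Ti(OiPr)4 (10 mol %), 4 Å MS, CH2Cl2, −20 °C; aq NaHCO3
Reagents that add atoms: tributyl(2-methylallyl)stannane, C=C(C)C[Sn](CCCC)(CCCC)CCCC
Why: Keck catalytic asymmetric methallylation forms C8–C9 and sets C8 as (S) under catalyst control; the symmetrical substitution of the allyl unit removes any α/γ regiochemical question.

**Step 6**
Reactants: 7 (4S,8S)-2,8-dimethyldodeca-1,11-dien-5-yn-4-ol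
Product: 8 (4S,5Z,8S)-2,8-dimethyldodeca-1,5,11-trien-4-ol
Conditions: H2 (1 atm), Pd/CaCO3 poisoned with Pb(OAc)2 (Lindlar catalyst), quinoline, EtOAc, rt, stopped after one equivalent of H2
Reagents that add atoms: none
Why: Lindlar semihydrogenation adds H2 syn to the alkyne and should stop at the Z-alkene C6=C7, the isolated mono- and 1,1-disubstituted alkenes being much slower on the poisoned catalyst.

**Step 7**
Reactants: 9 di-tert-butyl malonate
Product: 10 di-tert-butyl methylenemalonate (di-tert-butyl 2-methylidenepropanedioate)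
Conditions: (CH2O)n, KOAc, Cu(OAc)2, AcOH, 95 °C; distillation
Reagents that add atoms: paraformaldehyde (as formaldehyde), C=O
Why: Knoevenagel-type condensation with formaldehyde gives the methylenemalonate (C11–C13 plus one activating ester), whose tert-butyl groups make it stable enough to distil and store.

**Step 8**
Reactants: 8 (4S,5Z,8S)-2,8-dimethyldodeca-1,5,11-trien-4-ol; 10 di-tert-butyl methylenemalonate
Product: 13 di-tert-butyl 2-({[(4S,5Z,8S)-2,8-dimethyldodeca-1,5,11-trien-4-yl]oxy}methyl)propanedioate, via lithium alkoxide 11 (not isolated), via lithium enolate 12 (not isolated)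
Conditions: n-BuLi (1.0 equiv), THF, −78 °C; 10, −78 → −20 °C; AcOH
Reagents that add atoms: none
Why: Oxa-Michael addition of the lithium alkoxide to the doubly activated, unhindered acceptor forms the O8–C13 tether and ends at the stabilised malonate enolate, which is quenched with acid; low temperature and the lithium counter-ion keep the anionic oxy-Cope rearrangement of the 1,5-dien-3-olate silent, and C8 is not touched.

**Step 9**
Reactants: 13 di-tert-butyl 2-({[(4S,5Z,8S)-2,8-dimethyldodeca-1,5,11-trien-4-yl]oxy}methyl)propanedioate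
Product: 15 tert-butyl (1R,4S,5R,6S)-4-[(2S)-2-methylhex-5-en-1-yl]-6-(2-methylprop-2-en-1-yl)-2-oxo-3,7-dioxabicyclo[3.3.0]octane-1-carboxylate, via iodide 14 (not isolated)
Conditions: I2 (1.1 equiv), Ti(OtBu)4 (1.1 equiv), ClCH2CH2Cl, rt, dark; then 70 °C; aq Na2S2O3/NaHCO3 work-up
Reagents that add atoms: none
Why: Mechanism: Ti(OtBu)4 turns the malonate into its titanium enolate, C11 attacks C7 anti to the iodonium ion that I2 forms reversibly on C6=C7 (gives 14), and on warming the carbonyl oxygen of the tert-butyl ester lying cis to the side chain displaces iodide from C6 with inversion, after which the dialkoxycarbenium ion sheds 2-methylpropene. The closest known reaction type is the ionic iodocarbocyclisation of 4-alkenylmalonates with I2 and Ti(OtBu)4 followed by thermal closure of the iodo esters to bicyclic γ-lactones. Ring C closes 5-exo-trig and ring B 5-exo-tet. C7 is controlled by C8, because allylic 1,3-strain in the Z-alkene keeps H8 in the alkene plane so that the O8-tethered carbon reaches one face only and C6 ends trans to C9 on ring C; C6 is controlled by the Z geometry, because anti addition followed by inversion amounts to a syn addition of C11 and O that leaves C5 and C8 cis on ring B (H6 and H7 cis); C11 follows from the cis fusion that a bicyclo[3.3.0] frame demands. The step needs chemoselectivity among three alkenes and 5-exo over 6-endo closure: only C6=C7 lies within five-ring reach of C11, attack on C10 of the methallyl group would have to join two quaternary carbons in a six-ring closure, the vinyl group is out of reach, and unproductive iodonium ions revert. Ti(OtBu)4 cannot scramble tert-butyl esters and takes up the HI that both stages release.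

**Step 10**
Reactants: 15 tert-butyl (1R,4S,5R,6S)-4-[(2S)-2-methylhex-5-en-1-yl]-6-(2-methylprop-2-en-1-yl)-2-oxo-3,7-dioxabicyclo[3.3.0]octane-1-carboxylate
Product: 17 (1S,4S,5R,6S)-4-[(2S)-2-methylhex-5-en-1-yl]-6-(2-methylprop-2-en-1-yl)-3,7-dioxabicyclo[3.3.0]octan-2-one, via carboxylic acid 16 (not isolated)
Conditions: silica gel, PhMe, 110 °C
Reagents that add atoms: none
Why: Silica-promoted E1-type cleavage of the tert-butyl ester is followed by thermal decarboxylation of the malonic-type acid 16; protonation at C11 can only give the cis-fused bicycle, and removal of the quaternary centre frees C13 for the later SN2 opening.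

**Step 11**
Reactants: 17 (1S,4S,5R,6S)-4-[(2S)-2-methylhex-5-en-1-yl]-6-(2-methylprop-2-en-1-yl)-3,7-dioxabicyclo[3.3.0]octan-2-one
Product: 18 (4S,6S,7R,8S,11S)-8,13-epoxygermacr-1(10)-en-12,6-olide (tricycle A/B/C; ring-cis C1=C10)
Conditions: second-generation Hoveyda–Grubbs catalyst (10 mol %), tetrafluoro-1,4-benzoquinone, PhMe (0.5 mM), 100 °C
Reagents that add atoms: none
Why: Ring-closing metathesis of a vinyl group with a methallyl group, a pairing known to close ten-membered carbocycles on rigid lactone templates, forms ring A; the masked acrylate cannot interfere, and the reversible closure should settle on the less strained ring-cis trisubstituted alkene.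

**Step 12**
Reactants: 18 (4S,6S,7R,8S,11S)-8,13-epoxygermacr-1(10)-en-12,6-olide
Product: 20 (4S,6S,7R,8S)-8-hydroxygermacra-1(10),11(13)-dien-12,6-olide (ring-cis C1=C10), via bromo borinate 19 (not isolated)
Conditions: Me2BBr, Et3N (0.2 equiv), CH2Cl2, 0 °C → rt; then DBU, 0 °C; aq NaHCO3
Reagents that add atoms: none
Why: Regioselective SN2 cleavage of the cyclic ether by Me2BBr (boron on O8, bromide at the primary C13 rather than the secondary C8) followed by E1cB-type dehydrobromination of the β-bromo lactone with DBU unveils C11=C13 and C8–OH, and re-closure would be a disfavoured 5-endo-trig oxa-Michael addition.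

**Step 13**
Reactants: 20 (4S,6S,7R,8S)-8-hydroxygermacra-1(10),11(13)-dien-12,6-olide; 21 (tert-butyldimethylsilyloxy)acetic acid
Product: 22 (4S,6S,7S,8S)-8-[(tert-butyldimethylsilyloxy)acetoxy]germacra-1(10),11(13)-dien-12,6-olide
Conditions: DCC, DMAP, CH2Cl2, 0 °C → rt
Reagents that add atoms: none
Why: Steglich esterification acylates the only free hydroxyl group with retention at C8, and the silyl ether keeps the glycolate oxygen distinct from the C14 oxygen that is still to come.

**Step 14**
Reactants: 22 (4S,6S,7S,8S)-8-[(tert-butyldimethylsilyloxy)acetoxy]germacra-1(10),11(13)-dien-12,6-olide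
Product: 23 14-hydroxy derivative of 22 (CH2OH trans to C2)
Conditions: SeO2 (cat.), tBuOOH, CH2Cl2, 0 °C → rt
Reagents that add atoms: tert-butyl hydroperoxide, CC(C)(C)OO (oxygen passed on through selenium dioxide, O=[Se]=O)
Why: Riley allylic oxidation (ene reaction, then [2,3]-sigmatropic shift) hydroxylates the methyl group on the more substituted alkene carbon, as known for C10-methyl germacranolides that carry an α-methylene lactone; the shift returns the alkene with CH2OH trans to C2, and the C8 ester deactivates the competing C9 methylene.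

**Step 15**
Reactants: 23 14-hydroxy derivative of 22
Product: 24 14-acetate of 23
Conditions: Ac2O, pyridine, DMAP (cat.), CH2Cl2, 0 °C
Reagents that add atoms: acetic anhydride, CC(=O)OC(C)=O
Why: Standard O-acetylation of the single free primary allylic alcohol.

**Step 16**
Reactants: 24 14-acetate of 23
Product: 25 target CNP0156635.1 [(4S,6S,7S,8S)-14-acetoxy-8-(hydroxyacetoxy)germacra-1(10),11(13)-dien-12,6-olide]
Conditions: HF·pyridine, THF, 0 °C
Reagents that add atoms: none
Why: Fluoride-mediated desilylation under buffered acidic conditions frees the glycolate hydroxyl group without touching the two esters, the lactone or the Michael acceptor.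

**Compound list**

1 | (S)-citronellal | O=CC[C@@H](C)CCC=C(C)C | starting material
2 | (4S)-4,8-dimethylnon-7-en-1-yne | C#CC[C@@H](C)CCC=C(C)C | intermediate
3 | (4S)-4-methylhept-6-ynal | C#CC[C@@H](C)CCC=O | intermediate
4 | (5S)-5-methyloct-1-en-7-yne | C#CC[C@@H](C)CCC=C | intermediate
5 | lithium acetylide of 4 | [Li]C#CC[C@@H](C)CCC=C | intermediate
6 | (5S)-5-methylnon-8-en-2-ynal | O=CC#CC[C@@H](C)CCC=C | intermediate
7 | (4S,8S)-2,8-dimethyldodeca-1,11-dien-5-yn-4-ol | C=C(C)C[C@H](O)C#CC[C@@H](C)CCC=C | intermediate
8 | (4S,5Z,8S)-2,8-dimethyldodeca-1,5,11-trien-4-ol | C=C(C)C[C@H](O)/C=C\C[C@@H](C)CCC=C | intermediate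
9 | di-tert-butyl malonate | CC(C)(C)OC(=O)CC(=O)OC(C)(C)C | starting material
10 | di-tert-butyl methylenemalonate | C=C(C(=O)OC(C)(C)C)C(=O)OC(C)(C)C | intermediate
11 | lithium alkoxide of 8 | C=C(C)C[C@H](O[Li])/C=C\C[C@@H](C)CCC=C | intermediate
12 | lithium enolate of 13 | C=C(C)C[C@H](OCC(C(=O)OC(C)(C)C)=C(O[Li])OC(C)(C)C)/C=C\C[C@@H](C)CCC=C | intermediate
13 | di-tert-butyl 2-({[(4S,5Z,8S)-2,8-dimethyldodeca-1,5,11-trien-4-yl]oxy}methyl)propanedioate | C=C(C)C[C@H](OCC(C(=O)OC(C)(C)C)C(=O)OC(C)(C)C)/C=C\C[C@@H](C)CCC=C | intermediate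
14 | di-tert-butyl (4R,5S)-4-[(1R,3S)-1-iodo-3-methylhept-6-en-1-yl]-5-(2-methylprop-2-en-1-yl)oxolane-3,3-dicarboxylate | C=C(C)C[C@@H]1OCC(C(=O)OC(C)(C)C)(C(=O)OC(C)(C)C)[C@H]1[C@H](I)C[C@@H](C)CCC=C | intermediate
15 | tert-butyl (1R,4S,5R,6S)-4-[(2S)-2-methylhex-5-en-1-yl]-6-(2-methylprop-2-en-1-yl)-2-oxo-3,7-dioxabicyclo[3.3.0]octane-1-carboxylate | C=C(C)C[C@@H]1OC[C@@]2(C(=O)OC(C)(C)C)C(=O)O[C@@H](C[C@@H](C)CCC=C)[C@@H]12 | intermediate
16 | (1S,4S,5R,6S)-4-[(2S)-2-methylhex-5-en-1-yl]-6-(2-methylprop-2-en-1-yl)-2-oxo-3,7-dioxabicyclo[3.3.0]octane-1-carboxylic acid | C=C(C)C[C@@H]1OC[C@@]2(C(=O)O)C(=O)O[C@@H](C[C@@H](C)CCC=C)[C@@H]12 | intermediate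
17 | (1S,4S,5R,6S)-4-[(2S)-2-methylhex-5-en-1-yl]-6-(2-methylprop-2-en-1-yl)-3,7-dioxabicyclo[3.3.0]octan-2-one | C=C(C)C[C@@H]1OC[C@H]2C(=O)O[C@@H](C[C@@H](C)CCC=C)[C@@H]12 | intermediate
18 | (4S,6S,7R,8S,11S)-8,13-epoxygermacr-1(10)-en-12,6-olide, ring-cis alkene | O=C1O[C@H]2C[C@@H](C)CC/C=C(/C)C[C@@H]3OC[C@@H]1[C@@H]23 | intermediate
19 | 13-bromo-11,13-dihydro derivative of 20 as its O8 dimethylborinate | BrC[C@H]1C(=O)O[C@H]2C[C@@H](C)CC/C=C(/C)C[C@H](OB(C)C)[C@@H]12 | intermediate
20 | (4S,6S,7R,8S)-8-hydroxygermacra-1(10),11(13)-dien-12,6-olide, ring-cis alkene | C=C1C(=O)O[C@H]2C[C@@H](C)CC/C=C(/C)C[C@H](O)[C@@H]12 | intermediate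
21 | (tert-butyldimethylsilyloxy)acetic acid | CC(C)(C)[Si](C)(C)OCC(=O)O | starting material
22 | (4S,6S,7S,8S)-8-[(tert-butyldimethylsilyloxy)acetoxy]germacra-1(10),11(13)-dien-12,6-olide | C=C1C(=O)O[C@H]2C[C@@H](C)CC/C=C(/C)C[C@H](OC(=O)CO[Si](C)(C)C(C)(C)C)[C@@H]12 | intermediate
23 | 14-hydroxy derivative of 22 | C=C1C(=O)O[C@H]2C[C@@H](C)CC/C=C(/CO)C[C@H](OC(=O)CO[Si](C)(C)C(C)(C)C)[C@@H]12 | intermediate
24 | 14-acetate of 23 | C=C1C(=O)O[C@H]2C[C@@H](C)CC/C=C(/COC(C)=O)C[C@H](OC(=O)CO[Si](C)(C)C(C)(C)C)[C@@H]12 | intermediate
25 | CNP0156635.1 | C=C1C(=O)O[C@H]2C[C@@H](C)CC/C=C(/COC(C)=O)C[C@H](OC(=O)CO)[C@@H]12 | target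

**Step count**

Total step count: 16. Longest linear sequence: 15 (steps 1–6 and 8–16; step 7 is a one-step side branch).

**Steps most likely to fail**

Step 11. The ten-membered ring may close too slowly. The 1,1-disubstituted alkene engages the ruthenium carbene reluctantly, so intermolecular metathesis of the vinyl group and alkene migration can take over. The fallback replaces metathesis by a reductive carbonyl coupling.
- It sets out from 17. Exhaustive ozonolysis (O3, CH2Cl2, −78 °C; Me2S) cuts off both terminal methylene groups and should give the keto aldehyde F1.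
- An intramolecular McMurry coupling with low-valent titanium (TiCl3, Zn–Cu couple, DME, reflux, slow addition) then joins C1 and C10. This closure is known for ten-membered carbocycles from keto aldehydes.
- It comes back to the route at 18. The aldehyde and ketone are expected to couple faster than the lactone is attacked, and a ring-trans isomer, if formed, would be removed by chromatography.

Step 9. Several processes could cost material while the neutral ester oxygen closes ring B:
- iodide exchange at C6, which would erode its configuration;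
- loss of HI towards C5;
- retro-oxa-Michael loss of the tether.

The fallback separates the two bond formations and uses a much stronger oxygen nucleophile.
- It sets out from 14, now isolated after the room-temperature stage.
- TMSOTf and 2,6-lutidine in CH2Cl2, followed by aqueous work-up, cleave both tert-butyl esters to the iodo diacid F2.
- Cs2CO3 in DMF at rt closes the lactone by a classical carboxylate SN2 displacement with inversion, fast enough to outrun iodide exchange.
- This comes back to the route at 16, which is decarboxylated to 17 as in step 10.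

Step 12. Bromide may attack C8 instead of the β-branched C13, or the boron Lewis acid may engage the lactone or the trisubstituted alkene. The fallback opens ring C by reductive β-elimination instead of substitution.
- It sets out from 18. Enolisation with LiHMDS (THF, −78 °C) and bromination with NBS should give the α-bromo lactone F3, with bromine on the convex face, close to antiperiplanar to the C13–O8 bond.
- Treatment with Zn–Cu couple in THF at 60 °C triggers a Boord-type scission of the β-bromo ether, as known for 3-halotetrahydrofurans. This forms C11=C13 and the zinc alkoxide of O8.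
- It comes back to the route at 20 after aqueous work-up.

**Further compounds**

F1 | step 11 | (1S,4S,5R,6S)-4-[(2S)-2-methyl-5-oxopentyl]-6-(2-oxopropyl)-3,7-dioxabicyclo[3.3.0]octan-2-one | CC(=O)C[C@@H]1OC[C@H]2C(=O)O[C@@H](C[C@@H](C)CCC=O)[C@@H]12
F2 | step 9 | (4R,5S)-4-[(1R,3S)-1-iodo-3-methylhept-6-en-1-yl]-5-(2-methylprop-2-en-1-yl)oxolane-3,3-dicarboxylic acid | C=C(C)C[C@@H]1OCC(C(=O)O)(C(=O)O)[C@H]1[C@H](I)C[C@@H](C)CCC=C
F3 | step 12 | 11-bromo derivative of 18 (Br cis to H7) | O=C1O[C@H]2C[C@@H](C)CC/C=C(/C)C[C@@H]3OC[C@]1(Br)[C@@H]23
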